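**Retrosynthetic overview**
1. C40 → two Wittig olefinations (C11=C12, C11'=C12') of (2E,4E,6E)-2,7-dimethylocta-2,4,6-trienedial with two C15 phosphonium salts: end group A (3,6-epoxy bicycle) and end group B (3,5,6-triol).
2. Both C15 units come from two diastereomeric α-hydroxy ketones with the same C6 and opposite C3. C5-methyl is added by an organometal, C7=C8 comes from hydroxyl-directed alkyne reduction, and the oxygen bridge of A is closed by O6 attacking C3 with inversion.
3. Key step: the C5–C6 bond (carbinol carbon to carbinol carbon) is made by a carbene-catalysed intramolecular crossed benzoin of a racemic keto-aldehyde. The acyl-anion carbon C5 attacks the ynone carbonyl C6; the catalyst fixes C6 and the racemic C3 gives one diastereomer for each end group.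
4. The keto-aldehyde is built from 2,2-dimethylpent-4-enoic acid, (1,3-dioxolan-2-ylmethyl)magnesium bromide and (E)-3-methylpent-2-en-4-yn-1-ol.
5. Ring order: the cyclohexane ring of both end groups forms in the key step; the oxabicycle of A is closed last, before salt formation.

Assumption 1: the target is read as (3R,5R,6S,3'R,5'S,6'S)-3,6-epoxy-5,6,5',6'-tetrahydro-β,β-carotene-5,3',5',6'-tetrol; ring atoms of all intermediates are described in carotenoid numbering (C1 = CMe2, C3 = CH–O, C5 = C(Me)–O, C6 = carbon bearing the chain).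
Assumption 2: the (5aS,10bR) antipode of the aminoindanol triazolium catalyst is taken to give the C6 configuration shown; if the sense is opposite, the equally available (5aR,10bS) antipode is used with no other change.

Note on descriptors: with an alkyne at C7 the CIP descriptor of C6 is R; after reduction to the alkene the same geometry is 6S.

**Step 1**
Reactants: 1 2,2-dimethylpent-4-enoic acid
Product: 2 5-hydroxy-3,3-dimethyloxolan-2-one (racemic lactol, ring form of 2,2-dimethyl-4-oxobutanoic acid)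
Conditions: O3, CH2Cl2, −78 °C; Me2S, −78 → 23 °C
Reagents that add atoms: ozone, [O-][O+]=O
Why: Ozonolysis with reductive work-up cleaves the terminal alkene to the C3 aldehyde, which closes onto the acid as the lactol.

**Step 2**
Reactants: 2 5-hydroxy-3,3-dimethyloxolan-2-one; 3 (1,3-dioxolan-2-ylmethyl)magnesium bromide
Product: 5 5-(1,3-dioxolan-2-ylmethyl)-3,3-dimethyloxolan-2-one (racemic), via hydroxy acid 4 (not isolated)
Conditions: 3 (2.3 equiv), THF, −20 → 0 °C; aq. HCl to pH 3, 0 °C; PhMe, 50 °C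
Reagents that add atoms: none
Why: Grignard addition: the first equivalent opens the lactol to the carboxylate aldehyde, the second adds to the aldehyde, and the γ-hydroxy acid lactonises (gem-dimethyl effect); C3 is made racemic on purpose.

**Step 3**
Reactants: 5 5-(1,3-dioxolan-2-ylmethyl)-3,3-dimethyloxolan-2-one; 6 (E)-3-methylpent-2-en-4-yn-1-ol
Product: 8 (E)-10-(1,3-dioxolan-2-yl)-1,9-dihydroxy-3,7,7-trimethyldec-2-en-4-yn-6-one (racemic), via dilithio enynolate 7 (not isolated)
Conditions: 6 (1.25 equiv), n-BuLi (2.5 equiv), THF, −78 → −20 °C; 5, −78 → −40 °C; AcOH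
Reagents that add atoms: none
Why: Acetylide addition to a non-enolisable α,α-dimethyl lactone stops at the lithium hemiketalate, which gives the hydroxy ynone on work-up (lactone ring opening without over-addition).

**Step 4**
Reactants: 8 (E)-10-(1,3-dioxolan-2-yl)-1,9-dihydroxy-3,7,7-trimethyldec-2-en-4-yn-6-one
Product: 12 (E)-11-[(tert-butyldimethylsilyl)oxy]-5,5,9-trimethyl-6-oxo-3-[(triethylsilyl)oxy]undec-9-en-7-ynal (racemic), via mono-TBS ether 9 (not isolated), via bis-silyl acetal 10 (not isolated), via collidinium salt 11 (not isolated)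
Conditions: TBSCl (1.05 equiv), imidazole, CH2Cl2, −20 °C; then 2,4,6-collidine (5 equiv), Et3SiOTf (3.2 equiv), 0 °C; then H2O, 23 °C
Reagents that add atoms: tert-butyldimethylsilyl chloride, CC(C)(C)[Si](C)(C)Cl; triethylsilyl triflate, CC[Si](CC)(CC)OS(=O)(=O)C(F)(F)F; water, O
Why: Primary-selective silylation is followed by silyl triflate/collidine, which silylates the secondary alcohol and turns the dioxolane into a collidinium mixed acetal that water hydrolyses to the aldehyde (chemoselective non-acidic acetal cleavage), so the β-silyloxy aldehyde never meets acid or strong base.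

**Step 5 (key step)**
Reactants: 12 (E)-11-[(tert-butyldimethylsilyl)oxy]-5,5,9-trimethyl-6-oxo-3-[(triethylsilyl)oxy]undec-9-en-7-ynal (racemic)
Product: 14 (2R,5R)-2-[(3E)-5-{[tert-butyl(dimethyl)silyl]oxy}-3-methylpent-3-en-1-yn-1-yl]-2-hydroxy-3,3-dimethyl-5-[(triethylsilyl)oxy]cyclohexan-1-one (cis, carotenoid 3R,6R) and 15 its (2R,5S) diastereomer (trans, carotenoid 3S,6R), separated by chromatography, via Breslow intermediate 13 (not isolated)
Conditions: (5aS,10bR)-2-(pentafluorophenyl)-5a,10b-dihydro-4H,6H-indeno[2,1-b][1,2,4]triazolo[4,3-d][1,4]oxazin-2-ium tetrafluoroborate (15 mol %), iPr2NEt (15 mol %), 4 Å MS, PhMe, 23 °C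
Reagents that add atoms: none
Why: Proposed new method: the carbene adds to the aldehyde to give Breslow intermediate 13, whose nucleophilic acyl carbon C5 closes the six-membered ring by 6-exo attack on the non-enolisable, sterically open ynone carbonyl C6; the chiral triazolylidene dictates the carbonyl face while the remote C3 centre only chooses between an equatorial and an axial silyloxy group in the chair-like transition state, so both enantiomers of 12 react with the same sense at C6 and give the separable diastereomers 14 and 15 (a divergent reaction on a racemic mixture); the closest known reaction type is the triazolium-catalysed enantioselective intramolecular crossed aldehyde–ketone benzoin cyclisation.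

**Step 6 (end group B)**
Reactants: 14 cis α-hydroxy ketone (carotenoid 3R,6R)
Product: 18 (1S,2R,5R)-2-[(3E)-5-{[tert-butyl(dimethyl)silyl]oxy}-3-methylpent-3-en-1-yn-1-yl]-1,3,3-trimethyl-5-[(triethylsilyl)oxy]cyclohexane-1,2-diol (carotenoid 3R,5S,6R), via TMS ether 16 (not isolated), via lithium alkoxide 17 (not isolated)
Conditions: N-(trimethylsilyl)imidazole (1.5 equiv), THF, 23 °C; MeLi (4 equiv), −78 → −40 °C; MeOH, 23 °C, 1 h; AcOH
Reagents that add atoms: methyllithium, [Li]C
Why: Capping O6 as the TMS ether excludes chelation, so the ketone reacts from the chair with the 3-silyloxy group equatorial and O6 axial, where the axial C1 methyl blocks the axial trajectory (as in 3,3,5-trimethylcyclohexanone) and MeLi enters equatorially to give the axial 5-OH trans to O6 (5S); methanolic LiOMe then removes the TMS group (1,2-addition under steric approach control).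

**Step 7**
Reactants: 18 alkynyl diol (carotenoid 3R,5S,6R)
Product: 19 (1S,2S,5R)-2-[(1E,3E)-5-{[tert-butyl(dimethyl)silyl]oxy}-3-methylpenta-1,3-dien-1-yl]-1,3,3-trimethyl-5-[(triethylsilyl)oxy]cyclohexane-1,2-diol (carotenoid 3R,5S,6S)
Conditions: NaAlH2(OCH2CH2OCH3)2 (4 equiv), THF, 0 → 23 °C; aq. Rochelle salt
Reagents that add atoms: none
Why: The C6 alkoxyaluminate delivers hydride to C7 and the trans-hydroalumination product is protonated to the 7E alkene (hydroxyl-directed trans reduction of a propargylic alcohol); the 9E alkene and the silyl ethers are untouched.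

**Step 8**
Reactants: 19 bis-silyl diene diol (carotenoid 3R,5S,6S)
Product: 20 (1S,2S,4R)-1-[(1E,3E)-5-hydroxy-3-methylpenta-1,3-dien-1-yl]-2,6,6-trimethylcyclohexane-1,2,4-triol (carotenoid 3R,5S,6S)
Conditions: Bu4NF (3 equiv), AcOH (3 equiv), THF, 0 → 23 °C
Reagents that add atoms: none
Why: Buffered fluoride removes both silyl ethers without acid, so the ionisable dienylic C6–OH (which under acid would be captured by the cis 3-OH) survives.

**Step 9**
Reactants: 20 tetraol (carotenoid 3R,5S,6S)
Product: 22 {(2E,4E)-3-methyl-5-[(1S,2S,4R)-1,2,4-trihydroxy-2,6,6-trimethylcyclohexyl]penta-2,4-dien-1-yl}triphenylphosphonium bromide, via allylic bromide 21 (not isolated)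
Conditions: CBr4 (1.05 equiv), PPh3 (2.5 equiv), 2,6-lutidine (0.3 equiv), CH2Cl2, −20 → 23 °C; precipitation from Et2O
Reagents that add atoms: carbon tetrabromide, BrC(Br)(Br)Br; triphenylphosphine, c1ccccc1P(c1ccccc1)c1ccccc1
Why: Appel bromination is selective for the primary allylic alcohol (tertiary alcohols inert, secondary slow at −20 °C) and the excess phosphine quaternises the bromide by SN2, all under neutral conditions that do not ionise C6.

**Step 10 (end group A)**
Reactants: 15 trans α-hydroxy ketone (carotenoid 3S,6R)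
Product: 23 (1R,2R,5S)-2-[(3E)-5-{[tert-butyl(dimethyl)silyl]oxy}-3-methylpent-3-en-1-yn-1-yl]-1,3,3-trimethyl-5-[(triethylsilyl)oxy]cyclohexane-1,2-diol (carotenoid 3S,5R,6R)
Conditions: MeMgBr (4 equiv), CH2Cl2/Et2O, −78 → −20 °C; AcOH
Reagents that add atoms: methylmagnesium bromide, C[Mg]Br
Why: Here the magnesium alkoxide chelate (O6 equatorial, in plane with C5=O) is compatible with the preferred chair (3-silyloxy equatorial, slim alkynyl axial), the axial C1 methyl again blocks the axial trajectory, and the Grignard reagent enters equatorially past the alkynyl group to give the axial 5-OH cis to O6 (5R).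

**Step 11**
Reactants: 23 alkynyl diol (carotenoid 3S,5R,6R)
Product: 24 (1R,2R,4S)-1-[(3E)-5-{[tert-butyl(dimethyl)silyl]oxy}-3-methylpent-3-en-1-yn-1-yl]-2,6,6-trimethylcyclohexane-1,2,4-triol (carotenoid 3S,5R,6R)
Conditions: pyridinium p-toluenesulfonate (0.2 equiv), MeOH/CH2Cl2, 0 °C
Reagents that add atoms: none
Why: Mild acid methanolysis removes the secondary triethylsilyl ether faster than the primary TBS ether, and it is done at the alkyne stage where C6 (propargylic) cannot ionise.

**Step 12**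
Reactants: 24 alkynyl triol (carotenoid 3S,5R,6R)
Product: 25 (1S,2R,4S)-1-[(1E,3E)-5-{[tert-butyl(dimethyl)silyl]oxy}-3-methylpenta-1,3-dien-1-yl]-2,6,6-trimethylcyclohexane-1,2,4-triol (carotenoid 3S,5R,6S)
Conditions: NaAlH2(OCH2CH2OCH3)2 (5 equiv), THF, 0 → 23 °C; aq. Rochelle salt
Reagents that add atoms: none
Why: Hydroxyl-directed trans reduction of the propargylic alcohol as in step 7, done before the ether bridge exists because a propargylic ether would be opened to an allene, with a non-acidic work-up because acid would ionise C6 and let the trans 3-OH close to the wrong bicycle.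

**Step 13**
Reactants: 25 diene triol (carotenoid 3S,5R,6S)
Product: 27 (1S,2R,4R)-1-[(1E,3E)-5-{[tert-butyl(dimethyl)silyl]oxy}-3-methylpenta-1,3-dien-1-yl]-2,6,6-trimethyl-7-oxabicyclo[2.2.1]heptan-2-ol (carotenoid 3R,5R,6S), via alkoxyphosphonium salt 26 (not isolated)
Conditions: PPh3 (1.6 equiv), diisopropyl azodicarboxylate (1.6 equiv), THF, 0 → 40 °C
Reagents that add atoms: none
Why: Mitsunobu cyclodehydration: only the secondary 3-OH is activated, and the trans-disposed tertiary 6-OH displaces it through the boat with inversion (3S → 3R), leaving the 5-OH on the same side as the new bridge; no alkoxide is formed, which avoids Grob fragmentation of the 5-O/3-leaving-group pair.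

**Step 14**
Reactants: 27 bicyclic silyl ether (carotenoid 3R,5R,6S)
Product: 29 {(2E,4E)-5-[(1S,2R,4R)-2-hydroxy-2,6,6-trimethyl-7-oxabicyclo[2.2.1]heptan-1-yl]-3-methylpenta-2,4-dien-1-yl}triphenylphosphonium bromide, via allylic alcohol 28 (not isolated)
Conditions: PPh3·HBr (1.15 equiv), MeOH, 0 → 23 °C
Reagents that add atoms: triphenylphosphine hydrobromide, [Br-].c1ccccc1[PH+](c1ccccc1)c1ccccc1
Why: Acid methanolysis frees the primary allylic alcohol, which is substituted by the phosphine (standard C15 Wittig salt formation); the bicyclic ether tolerates this because an ionised C6 can only re-close to the same ether.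

**Step 15**
Reactants: 29 phosphonium bromide of end group A; 30 (2E,4E,6E)-2,7-dimethylocta-2,4,6-trienedial
Product: 32 (2E,4E,6E,8E,10E,12E)-13-[(1S,2R,4R)-2-hydroxy-2,6,6-trimethyl-7-oxabicyclo[2.2.1]heptan-1-yl]-2,7,11-trimethyltrideca-2,4,6,8,10,12-hexaenal, via ylide 31 (not isolated)
Conditions: 30 (4 equiv), NaOMe, MeOH/CH2Cl2, 0 → 23 °C; then EtOAc, reflux, Ar
Reagents that add atoms: none
Why: Wittig olefination of one aldehyde group of the excess dialdehyde (the rest is recovered); the semi-stabilised ylide gives an 11E/11Z mixture that is equilibrated thermally to the E isomer, and no stereocentre is touched.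

**Step 16**
Reactants: 32 C25 aldehyde; 22 phosphonium bromide of end group B
Product: 34 (3R,5R,6S,3'R,5'S,6'S)-3,6-epoxy-5,6,5',6'-tetrahydro-β,β-carotene-5,3',5',6'-tetrol (target), via ylide 33 (not isolated)
Conditions: NaOMe, MeOH/CH2Cl2, 23 °C; then heptane/EtOH, reflux, Ar, dark; crystallisation
Reagents that add atoms: none
Why: Second Wittig olefination joins C11' to C12' with all hydroxyl groups free, and neutral thermal isomerisation with crystallisation gives the all-E nonaene; acid is avoided because the triol end would cyclise.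

**Compound list**
1 | 2,2-dimethylpent-4-enoic acid | C=CCC(C)(C)C(=O)O | starting material
2 | 5-hydroxy-3,3-dimethyloxolan-2-one (racemic) | CC1(C)CC(O)OC1=O | intermediate
3 | (1,3-dioxolan-2-ylmethyl)magnesium bromide | Br[Mg]CC1OCCO1 | starting material
4 | 5-(1,3-dioxolan-2-yl)-4-hydroxy-2,2-dimethylpentanoic acid (racemic, as magnesium salt) | OC(CC1OCCO1)CC(C)(C)C(=O)O | intermediate (not isolated)
5 | 5-(1,3-dioxolan-2-ylmethyl)-3,3-dimethyloxolan-2-one (racemic) | CC1(C)CC(CC2OCCO2)OC1=O | intermediate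
6 | (E)-3-methylpent-2-en-4-yn-1-ol | C#C/C(C)=C/CO | starting material
7 | dilithium salt of 6 (alkoxide and acetylide) | [Li]C#C/C(C)=C/CO[Li] | intermediate (not isolated)
8 | (E)-10-(1,3-dioxolan-2-yl)-1,9-dihydroxy-3,7,7-trimethyldec-2-en-4-yn-6-one (racemic) | O=C(C#C/C(C)=C/CO)C(C)(C)CC(O)CC1OCCO1 | intermediate
9 | 1-O-TBS ether of 8 | O=C(C#C/C(C)=C/CO[Si](C)(C)C(C)(C)C)C(C)(C)CC(O)CC1OCCO1 | intermediate (not isolated)
10 | 1-O-TBS, 9-O-triethylsilyl ether of 8 | O=C(C#C/C(C)=C/CO[Si](C)(C)C(C)(C)C)C(C)(C)CC(O[Si](CC)(CC)CC)CC1OCCO1 | intermediate (not isolated)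
11 | N-(1-alkoxyalkyl)-2,4,6-trimethylpyridinium triflate formed from 10 (ring-opened dioxolane, glycol end silylated) | O=C(C#C/C(C)=C/CO[Si](C)(C)C(C)(C)C)C(C)(C)CC(O[Si](CC)(CC)CC)CC(OCCO[Si](CC)(CC)CC)[n+]1c(C)cc(C)cc1C.[O-]S(=O)(=O)C(F)(F)F | intermediate (not isolated)
12 | (E)-11-[(tert-butyldimethylsilyl)oxy]-5,5,9-trimethyl-6-oxo-3-[(triethylsilyl)oxy]undec-9-en-7-ynal (racemic) | O=CCC(O[Si](CC)(CC)CC)CC(C)(C)C(=O)C#C/C(C)=C/CO[Si](C)(C)C(C)(C)C | intermediate
13 | Breslow intermediate (enaminol) of 12 with the (5aS,10bR) triazolylidene | c1ccc2c(c1)C[C@@H]1OCC3=NN(c4c(F)c(F)c(F)c(F)c4F)C(=C(O)CC(O[Si](CC)(CC)CC)CC(C)(C)C(=O)C#C/C(C)=C/CO[Si](C)(C)C(C)(C)C)N3[C@H]21 | intermediate (not isolated)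
14 | cis α-hydroxy ketone, (2R,5R) (carotenoid 3R,6R) | CC(C)(C)[Si](C)(C)OC/C=C(C)/C#C[C@]1(O)C(C)(C)C[C@@H](O[Si](CC)(CC)CC)CC1=O | intermediate
15 | trans α-hydroxy ketone, (2R,5S) (carotenoid 3S,6R) | CC(C)(C)[Si](C)(C)OC/C=C(C)/C#C[C@]1(O)C(C)(C)C[C@H](O[Si](CC)(CC)CC)CC1=O | intermediate
16 | 6-O-TMS ether of 14 | CC(C)(C)[Si](C)(C)OC/C=C(C)/C#C[C@]1(O[Si](C)(C)C)C(C)(C)C[C@@H](O[Si](CC)(CC)CC)CC1=O | intermediate (not isolated)
17 | lithium 5-alkoxide of the methyl adduct of 16 | CC(C)(C)[Si](C)(C)OC/C=C(C)/C#C[C@]1(O[Si](C)(C)C)C(C)(C)C[C@@H](O[Si](CC)(CC)CC)C[C@]1(C)O[Li] | intermediate (not isolated)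
18 | alkynyl diol of end group B (carotenoid 3R,5S,6R) | CC(C)(C)[Si](C)(C)OC/C=C(C)/C#C[C@]1(O)C(C)(C)C[C@@H](O[Si](CC)(CC)CC)C[C@]1(C)O | intermediate
19 | diene diol of end group B (carotenoid 3R,5S,6S) | CC(C)(C)[Si](C)(C)OC/C=C(C)/C=C/[C@]1(O)C(C)(C)C[C@@H](O[Si](CC)(CC)CC)C[C@]1(C)O | intermediate
20 | (1S,2S,4R)-1-[(1E,3E)-5-hydroxy-3-methylpenta-1,3-dien-1-yl]-2,6,6-trimethylcyclohexane-1,2,4-triol | OC/C=C(C)/C=C/[C@]1(O)C(C)(C)C[C@@H](O)C[C@]1(C)O | intermediate
21 | allylic bromide of 20 | BrC/C=C(C)/C=C/[C@]1(O)C(C)(C)C[C@@H](O)C[C@]1(C)O | intermediate (not isolated)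
22 | C15 phosphonium bromide of end group B | [Br-].c1ccccc1[P+](c1ccccc1)(c1ccccc1)C/C=C(C)/C=C/[C@]1(O)C(C)(C)C[C@@H](O)C[C@]1(C)O | intermediate
23 | alkynyl diol of end group A (carotenoid 3S,5R,6R) | CC(C)(C)[Si](C)(C)OC/C=C(C)/C#C[C@]1(O)C(C)(C)C[C@H](O[Si](CC)(CC)CC)C[C@@]1(C)O | intermediate
24 | alkynyl triol of end group A (carotenoid 3S,5R,6R) | CC(C)(C)[Si](C)(C)OC/C=C(C)/C#C[C@]1(O)C(C)(C)C[C@H](O)C[C@@]1(C)O | intermediate
25 | diene triol of end group A (carotenoid 3S,5R,6S) | CC(C)(C)[Si](C)(C)OC/C=C(C)/C=C/[C@]1(O)C(C)(C)C[C@H](O)C[C@@]1(C)O | intermediate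
26 | 3-O-triphenylphosphonium salt of 25 (hydrazide counter-ion) | CC(C)(C)[Si](C)(C)OC/C=C(C)/C=C/[C@]1(O)C(C)(C)C[C@H](O[P+](c2ccccc2)(c2ccccc2)c2ccccc2)C[C@@]1(C)O.CC(C)OC(=O)N[N-]C(=O)OC(C)C | intermediate (not isolated)
27 | (1S,2R,4R)-1-[(1E,3E)-5-{[tert-butyl(dimethyl)silyl]oxy}-3-methylpenta-1,3-dien-1-yl]-2,6,6-trimethyl-7-oxabicyclo[2.2.1]heptan-2-ol | CC(C)(C)[Si](C)(C)OC/C=C(C)/C=C/[C@]12O[C@H](CC1(C)C)C[C@@]2(C)O | intermediate
28 | allylic alcohol from 27 (TBS removed) | OC/C=C(C)/C=C/[C@]12O[C@H](CC1(C)C)C[C@@]2(C)O | intermediate (not isolated)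
29 | C15 phosphonium bromide of end group A | [Br-].c1ccccc1[P+](c1ccccc1)(c1ccccc1)C/C=C(C)/C=C/[C@]12O[C@H](CC1(C)C)C[C@@]2(C)O | intermediate
30 | (2E,4E,6E)-2,7-dimethylocta-2,4,6-trienedial | O=C/C(C)=C/C=C/C=C(C)/C=O | starting material
31 | ylide of 29 | c1ccccc1[P+](c1ccccc1)(c1ccccc1)[CH-]/C=C(C)/C=C/[C@]12O[C@H](CC1(C)C)C[C@@]2(C)O | intermediate (not isolated)
32 | C25 aldehyde (all-E) carrying end group A | O=C/C(C)=C/C=C/C=C(C)/C=C/C=C(C)/C=C/[C@]12O[C@H](CC1(C)C)C[C@@]2(C)O | intermediate
33 | ylide of 22 | c1ccccc1[P+](c1ccccc1)(c1ccccc1)[CH-]/C=C(C)/C=C/[C@]1(O)C(C)(C)C[C@@H](O)C[C@]1(C)O | intermediate (not isolated)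
34 | (3R,5R,6S,3'R,5'S,6'S)-3,6-epoxy-5,6,5',6'-tetrahydro-β,β-carotene-5,3',5',6'-tetrol | CC(/C=C/C=C(C)/C=C/[C@]12O[C@H](CC1(C)C)C[C@@]2(C)O)=C\C=C\C=C(C)\C=C\C=C(C)\C=C\[C@]1(O)C(C)(C)C[C@@H](O)C[C@]1(C)O | target

**Totals**
Total step count: 16. Longest linear sequence: 12 (steps 1–5, 10–16).

**Three steps most likely to fail**

Step 5. The carbene may not override the C3 centre for one antipode of 12, and elimination of the β-silyloxy group or aldol closure could compete. Fallback, setting out from 14 and coming back at 24: step 5 is run to about half conversion as a kinetic resolution that gives only 14, and end group A is reached by inverting C3 instead of using the other enantiomer. Compound 14 is desilylated at O3 (pyridinium p-toluenesulfonate, MeOH) to the cis hydroxy ketone F1. Mitsunobu esterification with benzoic acid (PPh3, diisopropyl azodicarboxylate) inverts C3 and gives the trans benzoate F2. Excess MeMgBr then adds to the ketone under the chelate model of step 10 and cleaves the benzoate, giving 24.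

Step 6. Equatorial attack has to pass the axial 6-silyloxy group, and the wrong C5 epimer may form. Fallback, setting out from 14 and coming back at 19: the methyl carbon is introduced reversibly instead of irreversibly. Dimethylsulfoxonium methylide (Me3S(O)I, NaH, DMSO/THF) adds under thermodynamic control, places the new C–C bond equatorial and closes to the spiro-epoxide F3 with O5 trans to O6. NaAlH2(OCH2CH2OCH3)2 then opens the epoxide at CH2 and reduces the propargylic alkyne in the same operation, giving 19.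

Step 13. Closure through the boat may lose to elimination or to fragmentation of the activated 1,3-diol unit. Fallback, setting out from 14 and coming back at 27: the bridge is made by ionisation at C6 with retention in the 3R series instead of by displacement at C3. Wittig methylenation of 14 (Ph3P=CH2, PhMe, 60 °C) gives the exocyclic alkene F4. Epoxidation directed by the tertiary allylic 6-OH (VO(acac)2, t-BuOOH) gives the syn spiro-epoxide F5. NaAlH2(OCH2CH2OCH3)2 opens the epoxide and reduces the alkyne to the all-cis diene diol F6. Pyridinium p-toluenesulfonate in MeOH removes the triethylsilyl group to give the all-cis triol F7, and catalytic camphorsulfonic acid in CH2Cl2 ionises the dienylic C6–OH, which the cis 3-OH captures on the same face to give 27.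

**Further compounds**
F1 | step 5 | (2R,5R)-2-[(3E)-5-{[tert-butyl(dimethyl)silyl]oxy}-3-methylpent-3-en-1-yn-1-yl]-2,5-dihydroxy-3,3-dimethylcyclohexan-1-one | CC(C)(C)[Si](C)(C)OC/C=C(C)/C#C[C@]1(O)C(C)(C)C[C@@H](O)CC1=O
F2 | step 5 | (1S,4R)-4-[(3E)-5-{[tert-butyl(dimethyl)silyl]oxy}-3-methylpent-3-en-1-yn-1-yl]-4-hydroxy-3,3-dimethyl-5-oxocyclohexyl benzoate | CC(C)(C)[Si](C)(C)OC/C=C(C)/C#C[C@]1(O)C(C)(C)C[C@H](OC(=O)c2ccccc2)CC1=O
F3 | step 6 | spiro-epoxide of 14 at C5 with O5 trans to O6 (carotenoid 3R,6R series) | CC(C)(C)[Si](C)(C)OC/C=C(C)/C#C[C@]1(O)C(C)(C)C[C@@H](O[Si](CC)(CC)CC)C[C@@]12CO2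
F4 | step 13 | 5-methylidene analogue of 14 (C5=CH2 in place of C5=O) | CC(C)(C)[Si](C)(C)OC/C=C(C)/C#C[C@]1(O)C(C)(C)C[C@@H](O[Si](CC)(CC)CC)CC1=C
F5 | step 13 | spiro-epoxide of F4 with O5 cis to O6 | CC(C)(C)[Si](C)(C)OC/C=C(C)/C#C[C@]1(O)C(C)(C)C[C@@H](O[Si](CC)(CC)CC)C[C@]12CO2
F6 | step 13 | all-cis diene diol, 3-O-triethylsilyl (carotenoid 3R,5R,6S) | CC(C)(C)[Si](C)(C)OC/C=C(C)/C=C/[C@]1(O)C(C)(C)C[C@@H](O[Si](CC)(CC)CC)C[C@@]1(C)O
F7 | step 13 | all-cis diene triol (carotenoid 3R,5R,6S) | CC(C)(C)[Si](C)(C)OC/C=C(C)/C=C/[C@]1(O)C(C)(C)C[C@@H](O)C[C@@]1(C)O
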